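The data come from a simulation with made-up constants; the scatter is artificial.

G grew more slowly than J in the larch run, reaching 18.6% against 65.1% at 40.0 s, and how much more slowly was what I wanted to carry to the new flask.

- larch: Z 0.12 M; X 0.22 M; D 6 mM; run made earlier
- flask: Z 0.12 M; X 0.108 M; D 6.00 mM; time 2.0 min

- larch (time / s: J / %, G / %, Q / %): 10.0: 26.3, 5.4, 61.3; 15.0: 39.0, 10.1, 44.0; 20.0: 48.9, 13.5, 32.8; 25.0: 56.1, 14.3, 25.1; 30.0: 59.8, 16.6, 17.4; 40.0: 65.1, 18.6, 10.2

(each reading ± 1 percentage point)

- as a solid, counted per litre of solution: Z
- at the start none of Z is in solution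
- Q means what is dissolved; the solid is not counted in it

- the J in the flask at 2.0 min, as a percentage of the Z charged
- the G in the flask at 2.0 min, as a percentage of the Z charged
- the Q in the flask at 2.0 min, as a percentage of the Z charged

Reading down the table, I found J to G at 4.87 in the first row and 3.50 in the last, so the ratio fell as X was consumed. I took a ratio of one as the zero of my scale. As my own guess, I supposed that each G takes one X, as each J does. The last row then puts c_X at 0.120 M, down from 0.22 M. Multiplying the mean of those two by G/J gave, as a reading with its scatter, c* = 0.0485 M. I called this the even level: the c_X at which J and G are made equally fast. It is a selectivity factor written as a concentration.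

In the new flask X is the limiting reagent, 0.108 M against 0.12 M of Z. The next product is J with chance c_X/(c_X + c*). Summing this as c_X goes from its charge to zero gives G = c* ln((charge + c*)/c*). My reckoning was therefore G 47.4% and J 42.6%. Taking off the 5.00% of Z that I assigned to D left Q 5.00%.

The forecast gave J 53%, G 38% and Q 3.5%, holding that “rings compete far better”. My G stood above its figure.

The flask gave J 44.6%, G 42.9% and Q 7.54%.

    Q + D → L (k = 5.27 L mol⁻¹ s⁻¹)
    Z ⇌ Q, rate k2*(cs2 - [Q]) while solid is left; crystals form when [Q] > cs2 (solubility = 0.110 M, k = 0.223 s⁻¹)
    Q + X → J (k = 0.311 L mol⁻¹ s⁻¹)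
    Q + X → G, rate k4*[Q] as long as [X] is above zero (k = 0.0136 s⁻¹)

In the neighbour flask charged with 0.027 M of X, where X stood at 0%, the even level gives G 17.9%, and the flask held 17.5%. The asked flask had not quite come to rest at 2.0 min: 2.8% of its X remained, a c_X of 0.00304 M, below c*. Summed as c_X goes to zero, the rule sends 97.0% of that remainder to G. Left ten times as long, the flask reached X 0%, G rose by 2.5 percentage points, J rose by 0.085 points, and Q fell to 5.00%.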